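**Retrosynthetic overview**
Numbering: anhydride ring O–C1(=O)–C2H2–C3H–C25(=O). The chain continues as C4H(OH), C5H2, C6H=C7(C24HO), C8H2, C9H2, C10H=C11 and on to the chain end.
End game: C4–OH is freed last from a TBS ether. The only ring, the five-membered anhydride (O, C1, C2, C3, C25), is closed just before that by dehydration of the C1/C25 diacid. C24 is taken from ester to aldehyde after the coupling.
Key disconnection C7–C8: the C16 hydrocarbon part, as a B-alkyl-9-BBN, is transferred to C7 of a C6≡C7 ynoate by phosphine-catalysed anti-carboboration, and the C6–B bond is then protonolysed.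
Enabling feature: C7 is both the α-carbon of the C24 carbonyl and one end of C6=C7, whose other end carries only H and C5, so C24(=O)–C7=C6H is a masked ynoate. C8 is homoallylic to C10=C11, so C8–B comes from the vinyl end of a C8=C9–C10=C11 diene.
C3 and C4 come from one Evans syn aldol of a succinyl imide with a β,γ-alkynyl aldehyde. The tetraene comes from farnesol.

Key step: step 10

Remark: the hydroxy anhydride is taken as an isolable compound as drawn, and commercial (2E,6E)-farnesol is taken as geometrically pure.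

Step 1
Reactants: 1 (2E,6E)-farnesol
Product: 2 (2E,6E)-farnesal
Conditions: MnO2, CH2Cl2, rt
Reagents that add atoms: none
Why: Allylic oxidation with MnO2 stops at the enal and should leave the 2E geometry and the isolated trisubstituted alkenes untouched.

Step 2
Reactants: 2 (2E,6E)-farnesal
Product: 3 (3E,7E)-4,8,12-trimethyltrideca-1,3,7,11-tetraene
Conditions: MePPh3Br, n-BuLi, THF, 0 °C; then 2, 0 °C → rt
Reagents that add atoms: methyltriphenylphosphonium bromide, C[P+](c1ccccc1)(c1ccccc1)c1ccccc1.[Br-]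
Why: Wittig methylenation with the non-stabilised ylide turns the aldehyde into the terminal vinyl group without touching the adjacent E double bond.

Step 3
Reactants: 4 4-tert-butoxy-4-oxobutanoic acid; 5 (4S)-4-benzyl-1,3-oxazolidin-2-one
Product: 7 tert-butyl 4-[(4S)-4-benzyl-2-oxo-1,3-oxazolidin-3-yl]-4-oxobutanoate, via mixed pivalic anhydride 6 (not isolated)
Conditions: PivCl, Et3N, THF, −20 °C; then 5, LiCl, −20 °C → rt
Reagents that add atoms: none
Why: Mixed-anhydride N-acylation, in which the hindered pivaloyl carbonyl is spared so that only the succinyl group is transferred to the LiCl/Et3N-activated oxazolidinone.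

Step 4
Reactants: 8 4-(trimethylsilyl)but-3-yn-1-ol
Product: 9 4-(trimethylsilyl)but-3-ynal
Conditions: Dess–Martin periodinane, CH2Cl2, 0 °C → rt; used crude
Reagents that add atoms: none
Why: Dess–Martin oxidation runs under nearly neutral conditions, which should keep the β,γ-alkynyl aldehyde from isomerising to the allenyl aldehyde.

Step 5
Reactants: 7 tert-butyl 4-[(4S)-4-benzyl-2-oxo-1,3-oxazolidin-3-yl]-4-oxobutanoate; 9 4-(trimethylsilyl)but-3-ynal
Product: 12 tert-butyl (3S,4R)-3-{[(4S)-4-benzyl-2-oxo-1,3-oxazolidin-3-yl]carbonyl}-4-hydroxy-7-(trimethylsilyl)hept-6-ynoate, via Z-dibutylboron enolate 10 (not isolated), via dibutylboron aldolate 11 (not isolated)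
Conditions: Bu2BOTf, Et3N, CH2Cl2, −78 → 0 °C; 9, −78 → 0 °C; pH 7 buffer, MeOH, 30% H2O2, 0 °C
Reagents that add atoms: none
Why: Evans syn aldol, in which soft enolisation takes place only on the imide side, the Z-boron enolate adds through a Zimmerman–Traxler chair on the face away from the benzyl group and so sets C3 (S) and C4 (R) together, and the tert-butyl ester resists lactonisation by the new hydroxyl.

Step 6
Reactants: 12 syn aldol
Product: 13 tert-butyl (3S,4R)-3-{[(4S)-4-benzyl-2-oxo-1,3-oxazolidin-3-yl]carbonyl}-4-[(tert-butyldimethylsilyl)oxy]-7-(trimethylsilyl)hept-6-ynoate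
Conditions: TBSOTf, 2,6-lutidine, CH2Cl2, −78 → 0 °C
Reagents that add atoms: tert-butyldimethylsilyl triflate, CC(C)(C)[Si](C)(C)OS(=O)(=O)C(F)(F)F
Why: Silyl triflate O-silylation of a hindered secondary alcohol under buffered conditions blocks retro-aldol, lactonisation and later oxa-Michael reactions without touching either stereocentre.

Step 7
Reactants: 13 TBS-protected aldol imide
Product: 15 (2S,3R)-2-(2-tert-butoxy-2-oxoethyl)-3-[(tert-butyldimethylsilyl)oxy]hex-5-ynoic acid, via peroxy acid 14 (not isolated)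
Conditions: LiOH, H2O2, THF/H2O, 0 °C → rt; Na2SO3; HCl to pH 3
Reagents that add atoms: hydrogen peroxide, OO
Why: Hydroperoxide-mediated auxiliary removal attacks the exocyclic imide carbonyl selectively, and the basic medium should cleave the C(sp)–Si bond in the same operation, with neither event touching C3 or C4.

Step 8
Reactants: 15 carboxylic acid
Product: 16 di-tert-butyl (2S)-2-{(1R)-1-[(tert-butyldimethylsilyl)oxy]but-3-yn-1-yl}butanedioate
Conditions: O-tert-butyl-N,N′-diisopropylisourea, CH2Cl2, rt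
Reagents that add atoms: O-tert-butyl-N,N′-diisopropylisourea, CC(C)NC(=NC(C)C)OC(C)(C)C
Why: O-alkylisourea esterification tert-butylates even a hindered acid under neutral conditions, so the α-stereocentre is not at risk.

Step 9
Reactants: 16 terminal alkyne
Product: 17 di-tert-butyl (2S)-2-{(1R)-1-[(tert-butyldimethylsilyl)oxy]-5-methoxy-5-oxopent-3-yn-1-yl}butanedioate
Conditions: PdCl2 (cat.), CuCl2, NaOAc, CO (1 atm), MeOH, rt
Reagents that add atoms: carbon monoxide, [C-]#[O+]; methanol, CO
Why: Oxidative alkoxycarbonylation of a terminal alkyne (alkynylpalladium formation, CO insertion, methanolysis, reoxidation by CuCl2) installs C24 in an acetate-buffered medium that needs no acetylide base and tolerates the esters and the silyl ether.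

Step 10
Reactants: 3 (3E,7E)-4,8,12-trimethyltrideca-1,3,7,11-tetraene; 17 ynoate
Product: 20 di-tert-butyl (2S)-2-[(1R,3E,7E,11E)-1-[(tert-butyldimethylsilyl)oxy]-4-(methoxycarbonyl)-8,12,16-trimethylheptadeca-3,7,11,15-tetraen-1-yl]butanedioate, via B-homofarnesyl-9-BBN 18 (not isolated), via C6-boryl acrylate 19 (not isolated)
Conditions: 3, 9-BBN-H, THF, 0 °C → rt; then 17, PBu3 (cat.), THF, 60 °C; then AcOH, 50 °C
Reagents that add atoms: none
Why: 9-BBN-H adds anti-Markovnikov to the only monosubstituted double bond of 3 (C8=C9), the three trisubstituted alkenes being far slower, so that boron sits on C8 in 18. PBu3 then adds to C6 of ynoate 17, whose C24 carbonyl oxygen is bound to the boron of 18, to give a β-phosphonio allenolate borate; the C8 alkyl group shifts from four-coordinate boron to the allenolate α-carbon C7 (the C7–C8 bond), and the resulting C6 ylide closes on boron and expels PBu3. The closest known reaction type is exactly this phosphine-catalysed anti-carboboration of alkynoates with B-alkyl-9-BBN reagents made by alkene hydroboration, followed by the classical protonolysis of an alkenylborane with a carboxylic acid, which goes with retention. No ring of the product and no stereocentre is formed; the element set is the C6=C7 geometry, fixed because boron in 19 stays coordinated to the C24 ester oxygen (cis to the ester, trans to C8), so that H replaces B cis to the ester and C8 ends up cis to C5, which is E. The regiochemistry (carbon to C7, boron to C6) is secured by the polarity of the ynoate and the site of phosphine attack, the exocyclic primary alkyl group migrates in preference to the bicyclic B–C bonds, and the aprotic, base-free medium leaves C3, C4, the silyl ether and the tert-butyl esters alone. In one flask a hydrocarbon and a linear ynoate thus become the full C25 chain with all four double bonds in place.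

Step 11
Reactants: 20 triester
Product: 21 di-tert-butyl (2S)-2-[(1R,3E,7E,11E)-1-[(tert-butyldimethylsilyl)oxy]-4-(hydroxymethyl)-8,12,16-trimethylheptadeca-3,7,11,15-tetraen-1-yl]butanedioate
Conditions: DIBAL-H, CH2Cl2, −78 °C; Rochelle salt
Reagents that add atoms: none
Why: In this DIBAL-H reduction the methyl enoate should go to the allylic alcohol at −78 °C while the two tert-butyl esters are shielded by their bulk.

Step 12
Reactants: 21 allylic alcohol
Product: 22 di-tert-butyl (2S)-2-[(1R,3E,7E,11E)-1-[(tert-butyldimethylsilyl)oxy]-4-formyl-8,12,16-trimethylheptadeca-3,7,11,15-tetraen-1-yl]butanedioate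
Conditions: MnO2, CH2Cl2, rt
Reagents that add atoms: none
Why: Allylic oxidation with MnO2 gives the enal, which is also the thermodynamically preferred E isomer, under neutral conditions that cannot trigger loss of the C4 silyloxy group.

Step 13
Reactants: 22 enal di-tert-butyl ester
Product: 24 (2S)-2-[(1R,3E,7E,11E)-1-[(tert-butyldimethylsilyl)oxy]-4-formyl-8,12,16-trimethylheptadeca-3,7,11,15-tetraen-1-yl]butanedioic acid, via bis(trimethylsilyl) ester 23 (not isolated)
Conditions: TMSOTf, 2,6-lutidine, CH2Cl2, 0 °C → rt; aq KH2PO4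
Reagents that add atoms: none
Why: Silyl triflate-mediated tert-butyl ester cleavage (carbonyl O-silylation, loss of isobutene with lutidine as proton acceptor, hydrolysis of the silyl esters on work-up) avoids free Brønsted acid, which the polyene would not tolerate, and should spare the TBS ether.

Step 14
Reactants: 24 diacid
Product: 25 (3S)-3-[(1R,3E,7E,11E)-1-[(tert-butyldimethylsilyl)oxy]-4-formyl-8,12,16-trimethylheptadeca-3,7,11,15-tetraen-1-yl]oxolane-2,5-dione
Conditions: DCC, CH2Cl2, 0 °C
Reagents that add atoms: none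
Why: Carbodiimide cyclodehydration, in which the second carboxyl group attacks the O-acylisourea in a 5-exo-trig closure to give the five-membered anhydride without added base, so that C3 should not epimerise.

Step 15
Reactants: 25 TBS-protected anhydride
Product: 26 (3S)-3-[(1R,3E,7E,11E)-4-formyl-1-hydroxy-8,12,16-trimethylheptadeca-3,7,11,15-tetraen-1-yl]oxolane-2,5-dione
Conditions: HF·pyridine, THF, 0 °C; Et2O, cold pH 7 buffer wash
Reagents that add atoms: none
Why: Fluoride-driven desilylation under anhydrous, weakly acidic conditions frees C4–OH, and the product should persist because acyl transfer to C1 would have to pass through a strained 2,6-dioxabicyclo[2.2.1]heptane-type tetrahedral intermediate.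

**Compound list**
1 | (2E,6E)-farnesol | CC(C)=CCC/C(C)=C/CC/C(C)=C/CO | starting material
2 | (2E,6E)-farnesal | CC(C)=CCC/C(C)=C/CC/C(C)=C/C=O | intermediate
3 | (3E,7E)-4,8,12-trimethyltrideca-1,3,7,11-tetraene | CC(C)=CCC/C(C)=C/CC/C(C)=C/C=C | intermediate
4 | 4-tert-butoxy-4-oxobutanoic acid (mono-tert-butyl succinate) | CC(C)(C)OC(=O)CCC(=O)O | starting material
5 | (4S)-4-benzyl-1,3-oxazolidin-2-one | O=C1N[C@@H](Cc2ccccc2)CO1 | starting material
6 | 4-tert-butoxy-4-oxobutanoic pivalic anhydride | CC(C)(C)OC(=O)CCC(=O)OC(=O)C(C)(C)C | intermediate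
7 | tert-butyl 4-[(4S)-4-benzyl-2-oxo-1,3-oxazolidin-3-yl]-4-oxobutanoate | CC(C)(C)OC(=O)CCC(=O)N1[C@@H](Cc2ccccc2)COC1=O | intermediate
8 | 4-(trimethylsilyl)but-3-yn-1-ol | C[Si](C)(C)C#CCCO | starting material
9 | 4-(trimethylsilyl)but-3-ynal | C[Si](C)(C)C#CCC=O | intermediate
10 | (Z)-O-dibutylboryl enolate of 7 | CCCCB(CCCC)O/C(=C\CC(=O)OC(C)(C)C)N1[C@@H](Cc2ccccc2)COC1=O | intermediate
11 | O-dibutylboryl aldolate of 12 | C[Si](C)(C)C#CC[C@@H](OB(CCCC)CCCC)[C@H](CC(=O)OC(C)(C)C)C(=O)N1[C@@H](Cc2ccccc2)COC1=O | intermediate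
12 | tert-butyl (3S,4R)-3-{[(4S)-4-benzyl-2-oxo-1,3-oxazolidin-3-yl]carbonyl}-4-hydroxy-7-(trimethylsilyl)hept-6-ynoate | C[Si](C)(C)C#CC[C@@H](O)[C@H](CC(=O)OC(C)(C)C)C(=O)N1[C@@H](Cc2ccccc2)COC1=O | intermediate
13 | TBS ether of 12 | C[Si](C)(C)C#CC[C@@H](O[Si](C)(C)C(C)(C)C)[C@H](CC(=O)OC(C)(C)C)C(=O)N1[C@@H](Cc2ccccc2)COC1=O | intermediate
14 | (2S,3R)-2-(2-tert-butoxy-2-oxoethyl)-3-[(tert-butyldimethylsilyl)oxy]hex-5-yneperoxoic acid | C#CC[C@@H](O[Si](C)(C)C(C)(C)C)[C@H](CC(=O)OC(C)(C)C)C(=O)OO | intermediate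
15 | (2S,3R)-2-(2-tert-butoxy-2-oxoethyl)-3-[(tert-butyldimethylsilyl)oxy]hex-5-ynoic acid | C#CC[C@@H](O[Si](C)(C)C(C)(C)C)[C@H](CC(=O)OC(C)(C)C)C(=O)O | intermediate
16 | di-tert-butyl (2S)-2-{(1R)-1-[(tert-butyldimethylsilyl)oxy]but-3-yn-1-yl}butanedioate | C#CC[C@@H](O[Si](C)(C)C(C)(C)C)[C@H](CC(=O)OC(C)(C)C)C(=O)OC(C)(C)C | intermediate
17 | di-tert-butyl (2S)-2-{(1R)-1-[(tert-butyldimethylsilyl)oxy]-5-methoxy-5-oxopent-3-yn-1-yl}butanedioate | COC(=O)C#CC[C@@H](O[Si](C)(C)C(C)(C)C)[C@H](CC(=O)OC(C)(C)C)C(=O)OC(C)(C)C | intermediate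
18 | 9-[(3E,7E)-4,8,12-trimethyltrideca-3,7,11-trien-1-yl]-9-borabicyclo[3.3.1]nonane | CC(C)=CCC/C(C)=C/CC/C(C)=C/CCB1C2CCCC1CCC2 | intermediate
19 | di-tert-butyl (2S)-2-[(1R,3E,7E,11E)-3-(9-borabicyclo[3.3.1]nonan-9-yl)-1-[(tert-butyldimethylsilyl)oxy]-4-(methoxycarbonyl)-8,12,16-trimethylheptadeca-3,7,11,15-tetraen-1-yl]butanedioate | CC(C)=CCC/C(C)=C/CC/C(C)=C/CC/C(C(=O)OC)=C(/B1C2CCCC1CCC2)C[C@@H](O[Si](C)(C)C(C)(C)C)[C@H](CC(=O)OC(C)(C)C)C(=O)OC(C)(C)C | intermediate
20 | di-tert-butyl (2S)-2-[(1R,3E,7E,11E)-1-[(tert-butyldimethylsilyl)oxy]-4-(methoxycarbonyl)-8,12,16-trimethylheptadeca-3,7,11,15-tetraen-1-yl]butanedioate | CC(C)=CCC/C(C)=C/CC/C(C)=C/CC/C(C(=O)OC)=C\C[C@@H](O[Si](C)(C)C(C)(C)C)[C@H](CC(=O)OC(C)(C)C)C(=O)OC(C)(C)C | intermediate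
21 | di-tert-butyl (2S)-2-[(1R,3E,7E,11E)-1-[(tert-butyldimethylsilyl)oxy]-4-(hydroxymethyl)-8,12,16-trimethylheptadeca-3,7,11,15-tetraen-1-yl]butanedioate | CC(C)=CCC/C(C)=C/CC/C(C)=C/CC/C(CO)=C\C[C@@H](O[Si](C)(C)C(C)(C)C)[C@H](CC(=O)OC(C)(C)C)C(=O)OC(C)(C)C | intermediate
22 | di-tert-butyl (2S)-2-[(1R,3E,7E,11E)-1-[(tert-butyldimethylsilyl)oxy]-4-formyl-8,12,16-trimethylheptadeca-3,7,11,15-tetraen-1-yl]butanedioate | CC(C)=CCC/C(C)=C/CC/C(C)=C/CC/C(C=O)=C\C[C@@H](O[Si](C)(C)C(C)(C)C)[C@H](CC(=O)OC(C)(C)C)C(=O)OC(C)(C)C | intermediate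
23 | bis(trimethylsilyl) ester of 24 | CC(C)=CCC/C(C)=C/CC/C(C)=C/CC/C(C=O)=C\C[C@@H](O[Si](C)(C)C(C)(C)C)[C@H](CC(=O)O[Si](C)(C)C)C(=O)O[Si](C)(C)C | intermediate
24 | (2S)-2-[(1R,3E,7E,11E)-1-[(tert-butyldimethylsilyl)oxy]-4-formyl-8,12,16-trimethylheptadeca-3,7,11,15-tetraen-1-yl]butanedioic acid | CC(C)=CCC/C(C)=C/CC/C(C)=C/CC/C(C=O)=C\C[C@@H](O[Si](C)(C)C(C)(C)C)[C@H](CC(=O)O)C(=O)O | intermediate
25 | (3S)-3-[(1R,3E,7E,11E)-1-[(tert-butyldimethylsilyl)oxy]-4-formyl-8,12,16-trimethylheptadeca-3,7,11,15-tetraen-1-yl]oxolane-2,5-dione | CC(C)=CCC/C(C)=C/CC/C(C)=C/CC/C(C=O)=C\C[C@@H](O[Si](C)(C)C(C)(C)C)[C@@H]1CC(=O)OC1=O | intermediate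
26 | (3S)-3-[(1R,3E,7E,11E)-4-formyl-1-hydroxy-8,12,16-trimethylheptadeca-3,7,11,15-tetraen-1-yl]oxolane-2,5-dione | CC(C)=CCC/C(C)=C/CC/C(C)=C/CC/C(C=O)=C\C[C@@H](O)[C@@H]1CC(=O)OC1=O | target

**Step count**
Total step count: 15. Longest linear sequence: 12 steps (3, 5, 6, 7, 8, 9, 10, 11, 12, 13, 14, 15).

**Steps most likely to fail**

Step 10. The phosphine may isomerise the ynoate through its acidic C5 methylene to an allenoate or dienoate, with loss of silanolate from C4, faster than the alkyl group is transferred. The O-chelated C6–B bond may also resist protonolysis. The fallback sets out from 17 and comes back at 21, replacing the organocatalytic carboboration by a stereodefined alkenyl iodide and a cross-coupling. Reduction of 17 with DIBAL-H (CH2Cl2, −78 °C) would give the propargylic alcohol F1. Hydroxyl-directed trans-hydrostannation (Bu3SnH, [Cp*RuCl]4, CH2Cl2, rt) would place tin on C7 and give the (Z)-alkenylstannane F2. Iododestannylation (I2, CH2Cl2, 0 °C) would give the (Z)-2-iodoallylic alcohol F3. A B-alkyl Suzuki–Miyaura coupling of F3 with borane 18 (PdCl2(dppf), AsPh3, Cs2CO3, DMF/THF/H2O, rt) would then form the same C7–C8 bond with retention and deliver 21.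

Step 15. The freed C4 hydroxyl may migrate onto the C1 carbonyl, switching the ring to the isomeric γ-lactone acid. The anhydride may also be opened by fluoride, pyridine or water during the fairly slow cleavage of a secondary TBS ether. The fallback sets out from 24 and comes back at 26, reversing the order of deprotection and ring closure. The silyl ether would be removed at the diacid stage (HF·pyridine, THF, 0 °C → rt) to give the hydroxy diacid F4, which would be used at once. One equivalent of DCC in CH2Cl2 at −20 °C, without any acyl-transfer catalyst, would then close the anhydride, because the neighbouring carboxyl group should intercept the O-acylisourea faster than the unactivated secondary alcohol.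

Step 13. Silyl activation of the enal may start a cation–olefin cyclisation with the C10=C11 double bond. It may also convert the enal into a silyl dienol ether, with erosion of the C6=C7 geometry on hydrolysis. The fallback sets out from 20 and comes back at 24, so that the Lewis-acidic step is run before the enal exists and the free carboxylates protect themselves during the reduction. TMSOTf/2,6-lutidine on 20 would give the bis(trimethylsilyl) ester F5 and, after aqueous KH2PO4, the diacid methyl enoate F6. Excess DIBAL-H (CH2Cl2, −78 °C) would first form aluminium carboxylates, which resist hydride at this temperature, and then reduce the enoate to the diacid allylic alcohol F7. TEMPO (cat.)/PhI(OAc)2 in CH2Cl2 would oxidise the allylic alcohol to the aldehyde and give 24.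

**Further compounds**
F1 | step 10 | di-tert-butyl (2S)-2-{(1R)-1-[(tert-butyldimethylsilyl)oxy]-5-hydroxypent-3-yn-1-yl}butanedioate | OCC#CC[C@@H](O[Si](C)(C)C(C)(C)C)[C@H](CC(=O)OC(C)(C)C)C(=O)OC(C)(C)C
F2 | step 10 | di-tert-butyl (2S)-2-[(1R,3Z)-1-[(tert-butyldimethylsilyl)oxy]-5-hydroxy-4-(tributylstannyl)pent-3-en-1-yl]butanedioate | OC/C([Sn](CCCC)(CCCC)CCCC)=C/C[C@@H](O[Si](C)(C)C(C)(C)C)[C@H](CC(=O)OC(C)(C)C)C(=O)OC(C)(C)C
F3 | step 10 | di-tert-butyl (2S)-2-[(1R,3Z)-1-[(tert-butyldimethylsilyl)oxy]-5-hydroxy-4-iodopent-3-en-1-yl]butanedioate | OC/C(I)=C/C[C@@H](O[Si](C)(C)C(C)(C)C)[C@H](CC(=O)OC(C)(C)C)C(=O)OC(C)(C)C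
F4 | step 15 | (2S)-2-[(1R,3E,7E,11E)-4-formyl-1-hydroxy-8,12,16-trimethylheptadeca-3,7,11,15-tetraen-1-yl]butanedioic acid | CC(C)=CCC/C(C)=C/CC/C(C)=C/CC/C(C=O)=C\C[C@@H](O)[C@H](CC(=O)O)C(=O)O
F5 | step 13 | bis(trimethylsilyl) ester of F6 | CC(C)=CCC/C(C)=C/CC/C(C)=C/CC/C(C(=O)OC)=C\C[C@@H](O[Si](C)(C)C(C)(C)C)[C@H](CC(=O)O[Si](C)(C)C)C(=O)O[Si](C)(C)C
F6 | step 13 | (2S)-2-[(1R,3E,7E,11E)-1-[(tert-butyldimethylsilyl)oxy]-4-(methoxycarbonyl)-8,12,16-trimethylheptadeca-3,7,11,15-tetraen-1-yl]butanedioic acid | CC(C)=CCC/C(C)=C/CC/C(C)=C/CC/C(C(=O)OC)=C\C[C@@H](O[Si](C)(C)C(C)(C)C)[C@H](CC(=O)O)C(=O)O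
F7 | step 13 | (2S)-2-[(1R,3E,7E,11E)-1-[(tert-butyldimethylsilyl)oxy]-4-(hydroxymethyl)-8,12,16-trimethylheptadeca-3,7,11,15-tetraen-1-yl]butanedioic acid | CC(C)=CCC/C(C)=C/CC/C(C)=C/CC/C(CO)=C\C[C@@H](O[Si](C)(C)C(C)(C)C)[C@H](CC(=O)O)C(=O)O
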